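**Plan**

Numbering: ring C1 (CH carrying the chain), C2 (CH–O-isovalerate), C3 (C=O), C4 (methyl-bearing epoxide carbon), C5 (epoxide CH), C6 (CH2); chain C7(=C14H2)–C8(=O)–C9=C10–C11(CH3)2–OOH.
Enabling feature: without the epoxide oxygen and the C2 ester the carbocycle is a 5-substituted 2-methylcyclohex-2-enone, in which C5–C6–C1 is an enal (C1 its β-carbon, C7 an acetal carbon on it) and C2–C3–C4(CH3) is the ethyl-ketone end of a 3-oxopentanoate.
Retrosynthetic cuts, last-made bond first: O–C11 (ene reaction), C7–C8 (Ni/Cr coupling), C7–C14 (methyl addition), the two epoxide C–O bonds, C2–O, and finally the ring bonds C1–C2 and C4=C5.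
Forward: the only carbocycle is closed first (step 2); the ring oxygens follow (C2–O, C3 reduction, directed epoxide); the chain is then grown from C7; C3 and C8 are oxidised together and the hydroperoxide comes last.
Stereochemistry: C1 from the chiral amine catalyst; C2 by enolate oxidation anti to the C1 substituent; the temporary C3 carbinol by axial hydride delivery; C4/C5 by vanadium delivery from that carbinol (cis to C1); C9=C10 E from the ene step.

Key step: step 2

Remark: the (S)-configured catalyst is taken to screen the face that leaves R at C1, the sense it shows with other carbon nucleophiles (otherwise its enantiomer is used); the carbinol centres made in steps 9 and 13 are epimer mixtures that are oxidised away.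

**Route**

Step 1
Reactants: 1 methyl 3-oxopentanoate; 2 allyl alcohol
Product: 3 allyl 3-oxopentanoate
Conditions: allyl alcohol (excess), DMAP (cat.), toluene, reflux, 4 Å sieves (MeOH removed)
Reagents that add atoms: none
Why: DMAP-catalysed transesterification of a β-keto ester, pulled to the allyl ester by removal of methanol; no stereocentre is involved.

Step 2
Reactants: 3 allyl 3-oxopentanoate; 4 (E)-4,4-dimethoxybut-2-enal
Product: 9 (5R)-5-(dimethoxymethyl)-2-methylcyclohex-2-en-1-one, via Michael adduct 5 (not isolated), via aldol 6 (not isolated), via cyclohexenone allyl ester 7 (not isolated), via keto acid 8 (not isolated)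
Conditions: (S)-2-{bis[3,5-bis(trifluoromethyl)phenyl](trimethylsilyloxy)methyl}pyrrolidine (10 mol %), PhCO2H (10 mol %), toluene, 0 °C to rt, then 40 °C; then Pd(PPh3)4 (2 mol %), morpholine, THF, rt to 40 °C
Reagents that add atoms: none
Why: The amine and enal 4 form an E-iminium ion with one face screened by the diaryl(silyloxy)methyl arm, so the enol of 3 adds through its C2 methylene to the β-carbon from the open face, which fixes C1 as R, and hydrolysis of the enamine releases aldehyde 5. The ethyl-ketone enol then attacks the C5 aldehyde through C4 in a 6-(enolendo)-exo-trig aldol closure of the only ring, and aldol 6 loses water to the conjugated enone 7. Pd(0) ionises the allyl ester, morpholine takes up the allyl fragment, and keto acid 8 loses CO2 to give 9 (Tsuji-type deallylation–decarboxylation). The closest known reaction type is the diarylprolinol-silyl-ether-catalysed Michael–aldol annulation of enals with β-keto esters to 5-substituted cyclohexenones, followed by decarboxylation. The step needs conjugate rather than direct attack on the enal and one ring-closure mode: iminium activation steers the soft dicarbonyl carbon to the β-position, and only C4 reaches the aldehyde through a six-membered transition state, every alternative being a four-membered ring. C7 rides through as a dimethyl acetal with neither an acidic hydrogen nor an electrophilic site, the stereocentres formed transiently at C2, C4 and C5 are erased by decarboxylation and dehydration, and the neutral palladium step spares the acetal.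

Step 3
Reactants: 9 (5R)-5-(dimethoxymethyl)-2-methylcyclohex-2-en-1-one
Product: 11 (5R,6S)-5-(dimethoxymethyl)-6-hydroxy-2-methylcyclohex-2-en-1-one, via sodium dienolate 10 (not isolated)
Conditions: NaHMDS, THF, −78 °C; then 2-(phenylsulfonyl)-3-phenyloxaziridine, −78 °C; aq. NH4Cl
Reagents that add atoms: 2-(phenylsulfonyl)-3-phenyloxaziridine, O=S(=O)(N1OC1c1ccccc1)c1ccccc1
Why: Kinetic α′-deprotonation gives the cross-conjugated dienolate, and oxygen transfer from the oxaziridine (Davis enolate hydroxylation) should occur on the face of C2 turned away from the neighbouring C1 substituent, placing the hydroxyl trans to it (6S).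

Step 4
Reactants: 11 (5R,6S)-5-(dimethoxymethyl)-6-hydroxy-2-methylcyclohex-2-en-1-one; 12 isovaleryl chloride
Product: 13 (1S,6R)-6-(dimethoxymethyl)-3-methyl-2-oxocyclohex-3-en-1-yl 3-methylbutanoate
Conditions: pyridine, DMAP (cat.), CH2Cl2, 0 °C
Reagents that add atoms: none
Why: DMAP-catalysed O-acylation of a secondary α-ketol with an acid chloride; the weak base leaves the C2 centre, already in its more stable trans arrangement, untouched.

Step 5
Reactants: 13 (1S,6R)-6-(dimethoxymethyl)-3-methyl-2-oxocyclohex-3-en-1-yl 3-methylbutanoate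
Product: 14 (1S,2S,6R)-6-(dimethoxymethyl)-2-hydroxy-3-methylcyclohex-3-en-1-yl 3-methylbutanoate
Conditions: NaBH4, CeCl3·7H2O, MeOH, −78 °C; AcOH quench at −78 °C
Reagents that add atoms: none
Why: Luche 1,2-reduction of the enone; axial hydride delivery to the half-chair that holds the C1 and C2 substituents equatorial should give the equatorial C3 alcohol, trans to the ester and cis to the C1 substituent, and the cold acidic quench prevents acyl migration.

Step 6
Reactants: 14 (1S,2S,6R)-6-(dimethoxymethyl)-2-hydroxy-3-methylcyclohex-3-en-1-yl 3-methylbutanoate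
Product: 15 (1R,2R,3S,4R,6S)-4-(dimethoxymethyl)-2-hydroxy-1-methyl-7-oxabicyclo[4.1.0]heptan-3-yl 3-methylbutanoate
Conditions: VO(acac)2 (cat.), t-BuOOH (decane), CH2Cl2, 0 °C to rt
Reagents that add atoms: tert-butyl hydroperoxide, CC(C)(C)OO
Why: Vanadium-catalysed hydroxyl-directed epoxidation of a cyclic allylic alcohol; the peroxide oxygen is delivered from the vanadate ester of the C3 hydroxyl to the same face of C4=C5, which sets C4 and C5 with the epoxide cis to that hydroxyl and therefore cis to the C1 substituent.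

Step 7
Reactants: 15 (1R,2R,3S,4R,6S)-4-(dimethoxymethyl)-2-hydroxy-1-methyl-7-oxabicyclo[4.1.0]heptan-3-yl 3-methylbutanoate
Product: 16 (1S,2R,3S,4R,6S)-2-[(tert-butyldimethylsilyl)oxy]-4-(dimethoxymethyl)-1-methyl-7-oxabicyclo[4.1.0]heptan-3-yl 3-methylbutanoate
Conditions: TBSOTf, 2,6-lutidine, CH2Cl2, −78 °C
Reagents that add atoms: tert-butyldimethylsilyl triflate, CC(C)(C)[Si](C)(C)OS(=O)(=O)C(F)(F)F
Why: Silylation of the hindered secondary alcohol with a silyl triflate at low temperature, faster than any reaction of the acetal or epoxide; it keeps C3 from being oxidised in step 10 and from carrying an alkoxide next to the ester in step 11.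

Step 8
Reactants: 16 (1S,2R,3S,4R,6S)-2-[(tert-butyldimethylsilyl)oxy]-4-(dimethoxymethyl)-1-methyl-7-oxabicyclo[4.1.0]heptan-3-yl 3-methylbutanoate
Product: 17 (1S,2R,3S,4R,6S)-2-[(tert-butyldimethylsilyl)oxy]-4-formyl-1-methyl-7-oxabicyclo[4.1.0]heptan-3-yl 3-methylbutanoate
Conditions: PPTS (cat.), acetone–H2O, 40 °C; product used crude
Reagents that add atoms: water, O
Why: Acid-catalysed acetal hydrolysis under a weak pyridinium acid, which should spare the TBS ether, the epoxide and the ester and should not enolise the aldehyde at C1.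

Step 9
Reactants: 17 (1S,2R,3S,4R,6S)-2-[(tert-butyldimethylsilyl)oxy]-4-formyl-1-methyl-7-oxabicyclo[4.1.0]heptan-3-yl 3-methylbutanoate
Product: 18 (1S,2R,3S,4S,6S)-2-[(tert-butyldimethylsilyl)oxy]-4-(1-hydroxyethyl)-1-methyl-7-oxabicyclo[4.1.0]heptan-3-yl 3-methylbutanoate
Conditions: MeMgBr (1.1 equiv), THF, −78 °C; aq. NH4Cl
Reagents that add atoms: methylmagnesium bromide, C[Mg]Br
Why: Grignard addition to the aldehyde, which at −78 °C outpaces attack on the hindered ester and enolisation; it brings in C14, and the new carbinol centre is formed without control because step 10 removes it.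

Step 10
Reactants: 18 (1S,2R,3S,4S,6S)-2-[(tert-butyldimethylsilyl)oxy]-4-(1-hydroxyethyl)-1-methyl-7-oxabicyclo[4.1.0]heptan-3-yl 3-methylbutanoate
Product: 19 (1S,2R,3S,4R,6S)-4-acetyl-2-[(tert-butyldimethylsilyl)oxy]-1-methyl-7-oxabicyclo[4.1.0]heptan-3-yl 3-methylbutanoate
Conditions: Dess–Martin periodinane, NaHCO3, CH2Cl2, 0 °C to rt; product used crude
Reagents that add atoms: none
Why: Dess–Martin oxidation of the secondary alcohol to the methyl ketone under buffered, non-basic conditions, so that the isovalerate β to the new carbonyl is not eliminated.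

Step 11
Reactants: 19 (1S,2R,3S,4R,6S)-4-acetyl-2-[(tert-butyldimethylsilyl)oxy]-1-methyl-7-oxabicyclo[4.1.0]heptan-3-yl 3-methylbutanoate
Product: 21 (1S,2R,3S,4R,6S)-2-[(tert-butyldimethylsilyl)oxy]-1-methyl-4-{1-[(trifluoromethanesulfonyl)oxy]ethenyl}-7-oxabicyclo[4.1.0]heptan-3-yl 3-methylbutanoate, via potassium enolate 20 (not isolated)
Conditions: KHMDS, THF, −78 °C; then N-(5-chloropyridin-2-yl)bis(trifluoromethanesulfonyl)imide (Comins' reagent), −78 °C; aq. NH4Cl
Reagents that add atoms: N-(5-chloropyridin-2-yl)bis(trifluoromethanesulfonyl)imide, O=S(=O)(N(c1ccc(Cl)cn1)S(=O)(=O)C(F)(F)F)C(F)(F)F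
Why: Kinetic deprotonation of the methyl ketone at the unhindered methyl group and O-sulfonylation of the terminal enolate (enol triflate formation) at −78 °C, where the enolate should be trapped before it can attack the neighbouring ester.

Step 12
Reactants: 22 4-methylpent-3-en-1-ol
Product: 23 4-methylpent-3-enal
Conditions: Dess–Martin periodinane, NaHCO3, CH2Cl2, 0 °C; filtered solution used at once
Reagents that add atoms: none
Why: Dess–Martin oxidation of a homoallylic primary alcohol under neutral conditions, which should keep the double bond out of conjugation with the new aldehyde.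

Step 13
Reactants: 21 (1S,2R,3S,4R,6S)-2-[(tert-butyldimethylsilyl)oxy]-1-methyl-4-{1-[(trifluoromethanesulfonyl)oxy]ethenyl}-7-oxabicyclo[4.1.0]heptan-3-yl 3-methylbutanoate; 23 4-methylpent-3-enal
Product: 25 (1S,2R,3S,4S,6S)-2-[(tert-butyldimethylsilyl)oxy]-4-(3-hydroxy-6-methylhepta-1,5-dien-2-yl)-1-methyl-7-oxabicyclo[4.1.0]heptan-3-yl 3-methylbutanoate, via alkenylchromium dichloride 24 (not isolated)
Conditions: CrCl2 (excess), NiCl2 (cat.), DMF, rt
Reagents that add atoms: none
Why: Nozaki–Hiyama–Kishi coupling, in which nickel inserts into the C7–OTf bond, the alkenyl group passes to chromium(III) and adds only to the aldehyde, forming C7–C8 in the presence of ester, epoxide and silyl ether; the C8 carbinol is formed as both epimers and oxidised in step 15.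

Step 14
Reactants: 25 (1S,2R,3S,4S,6S)-2-[(tert-butyldimethylsilyl)oxy]-4-(3-hydroxy-6-methylhepta-1,5-dien-2-yl)-1-methyl-7-oxabicyclo[4.1.0]heptan-3-yl 3-methylbutanoate
Product: 26 (1R,2R,3S,4S,6S)-2-hydroxy-4-(3-hydroxy-6-methylhepta-1,5-dien-2-yl)-1-methyl-7-oxabicyclo[4.1.0]heptan-3-yl 3-methylbutanoate
Conditions: Et3N·3HF, MeCN, rt
Reagents that add atoms: none
Why: Fluoride-driven cleavage of the silyl ether (desilylation) with a near-neutral HF source, chosen so that no free alkoxide forms next to the C2 ester (no acyl migration) and the epoxide is not opened.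

Step 15
Reactants: 26 (1R,2R,3S,4S,6S)-2-hydroxy-4-(3-hydroxy-6-methylhepta-1,5-dien-2-yl)-1-methyl-7-oxabicyclo[4.1.0]heptan-3-yl 3-methylbutanoate
Product: 27 (1S,3S,4S,6S)-1-methyl-4-(6-methyl-3-oxohepta-1,5-dien-2-yl)-2-oxo-7-oxabicyclo[4.1.0]heptan-3-yl 3-methylbutanoate
Conditions: Dess–Martin periodinane (excess), NaHCO3, CH2Cl2, 0 °C to rt; product used at once
Reagents that add atoms: none
Why: Twofold Dess–Martin oxidation turns the epoxy alcohol into the epoxy ketone and the allylic C8 carbinol into the enone in one operation, without base that would move the C10=C11 bond into conjugation or epimerise C2.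

Step 16
Reactants: 27 (1S,3S,4S,6S)-1-methyl-4-(6-methyl-3-oxohepta-1,5-dien-2-yl)-2-oxo-7-oxabicyclo[4.1.0]heptan-3-yl 3-methylbutanoate
Product: 28 (1S,3S,4S,6S)-4-[(4E)-6-hydroperoxy-6-methyl-3-oxohepta-1,4-dien-2-yl]-1-methyl-2-oxo-7-oxabicyclo[4.1.0]heptan-3-yl 3-methylbutanoate
Conditions: O2, tetraphenylporphyrin (cat.), visible light, CH2Cl2, −20 °C
Reagents that add atoms: oxygen, O=O
Why: Schenck ene reaction, in which singlet oxygen attacks the electron-rich C10=C11 bond, takes a hydrogen from C9 (allylic and α to the C8 ketone), bonds to C11 and shifts the double bond to C9=C10 as the E isomer in conjugation with the ketone, while the electron-poor C7=C14 bond should stay inert.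

**Compound list**

1 | methyl 3-oxopentanoate | CCC(=O)CC(=O)OC | starting material
2 | allyl alcohol (prop-2-en-1-ol) | C=CCO | starting material
3 | allyl 3-oxopentanoate | CCC(=O)CC(=O)OCC=C | intermediate
4 | (E)-4,4-dimethoxybut-2-enal | COC(OC)/C=C/C=O | starting material
5 | allyl 2-[(2R)-1,1-dimethoxy-4-oxobutan-2-yl]-3-oxopentanoate (both epimers at the ester-bearing carbon) | CCC(=O)C(C(=O)OCC=C)[C@@H](CC=O)C(OC)OC | intermediate (not isolated)
6 | allyl (6R)-6-(dimethoxymethyl)-4-hydroxy-3-methyl-2-oxocyclohexane-1-carboxylate (diastereomer mixture at C1, C3, C4) | C=CCOC(=O)C1C(=O)C(C)C(O)C[C@H]1C(OC)OC | intermediate (not isolated)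
7 | allyl (6R)-6-(dimethoxymethyl)-3-methyl-2-oxocyclohex-3-ene-1-carboxylate (both C1 epimers) | C=CCOC(=O)C1C(=O)C(C)=CC[C@H]1C(OC)OC | intermediate (not isolated)
8 | (6R)-6-(dimethoxymethyl)-3-methyl-2-oxocyclohex-3-ene-1-carboxylic acid | OC(=O)C1C(=O)C(C)=CC[C@H]1C(OC)OC | intermediate (not isolated)
9 | (5R)-5-(dimethoxymethyl)-2-methylcyclohex-2-en-1-one | COC(OC)[C@@H]1CC=C(C)C(=O)C1 | intermediate
10 | sodium (3R)-3-(dimethoxymethyl)-6-methylcyclohexa-1,5-dien-1-olate | COC(OC)[C@@H]1CC=C(C)C([O-])=C1.[Na+] | intermediate (not isolated)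
11 | (5R,6S)-5-(dimethoxymethyl)-6-hydroxy-2-methylcyclohex-2-en-1-one | COC(OC)[C@@H]1CC=C(C)C(=O)[C@H]1O | intermediate
12 | isovaleryl chloride (3-methylbutanoyl chloride) | CC(C)CC(Cl)=O | starting material
13 | (1S,6R)-6-(dimethoxymethyl)-3-methyl-2-oxocyclohex-3-en-1-yl 3-methylbutanoate | COC(OC)[C@@H]1CC=C(C)C(=O)[C@H]1OC(=O)CC(C)C | intermediate
14 | (1S,2S,6R)-6-(dimethoxymethyl)-2-hydroxy-3-methylcyclohex-3-en-1-yl 3-methylbutanoate | COC(OC)[C@@H]1CC=C(C)[C@H](O)[C@H]1OC(=O)CC(C)C | intermediate
15 | (1R,2R,3S,4R,6S)-4-(dimethoxymethyl)-2-hydroxy-1-methyl-7-oxabicyclo[4.1.0]heptan-3-yl 3-methylbutanoate | COC(OC)[C@@H]1C[C@@H]2O[C@]2(C)[C@H](O)[C@H]1OC(=O)CC(C)C | intermediate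
16 | (1S,2R,3S,4R,6S)-2-[(tert-butyldimethylsilyl)oxy]-4-(dimethoxymethyl)-1-methyl-7-oxabicyclo[4.1.0]heptan-3-yl 3-methylbutanoate | COC(OC)[C@@H]1C[C@@H]2O[C@]2(C)[C@H](O[Si](C)(C)C(C)(C)C)[C@H]1OC(=O)CC(C)C | intermediate
17 | (1S,2R,3S,4R,6S)-2-[(tert-butyldimethylsilyl)oxy]-4-formyl-1-methyl-7-oxabicyclo[4.1.0]heptan-3-yl 3-methylbutanoate | O=C[C@@H]1C[C@@H]2O[C@]2(C)[C@H](O[Si](C)(C)C(C)(C)C)[C@H]1OC(=O)CC(C)C | intermediate
18 | (1S,2R,3S,4S,6S)-2-[(tert-butyldimethylsilyl)oxy]-4-(1-hydroxyethyl)-1-methyl-7-oxabicyclo[4.1.0]heptan-3-yl 3-methylbutanoate (both carbinol epimers) | CC(O)[C@@H]1C[C@@H]2O[C@]2(C)[C@H](O[Si](C)(C)C(C)(C)C)[C@H]1OC(=O)CC(C)C | intermediate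
19 | (1S,2R,3S,4R,6S)-4-acetyl-2-[(tert-butyldimethylsilyl)oxy]-1-methyl-7-oxabicyclo[4.1.0]heptan-3-yl 3-methylbutanoate | CC(=O)[C@@H]1C[C@@H]2O[C@]2(C)[C@H](O[Si](C)(C)C(C)(C)C)[C@H]1OC(=O)CC(C)C | intermediate
20 | potassium 1-{(1S,2R,3S,4R,6S)-2-[(tert-butyldimethylsilyl)oxy]-1-methyl-3-[(3-methylbutanoyl)oxy]-7-oxabicyclo[4.1.0]heptan-4-yl}ethen-1-olate (ring numbered as in 19) | C=C([O-])[C@@H]1C[C@@H]2O[C@]2(C)[C@H](O[Si](C)(C)C(C)(C)C)[C@H]1OC(=O)CC(C)C.[K+] | intermediate (not isolated)
21 | (1S,2R,3S,4R,6S)-2-[(tert-butyldimethylsilyl)oxy]-1-methyl-4-{1-[(trifluoromethanesulfonyl)oxy]ethenyl}-7-oxabicyclo[4.1.0]heptan-3-yl 3-methylbutanoate | C=C(OS(=O)(=O)C(F)(F)F)[C@@H]1C[C@@H]2O[C@]2(C)[C@H](O[Si](C)(C)C(C)(C)C)[C@H]1OC(=O)CC(C)C | intermediate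
22 | 4-methylpent-3-en-1-ol | CC(C)=CCCO | starting material
23 | 4-methylpent-3-enal | CC(C)=CCC=O | intermediate
24 | alkenylchromium(III) dichloride derived from 21 (CrCl2 in place of OTf on C7) | C=C([Cr](Cl)Cl)[C@@H]1C[C@@H]2O[C@]2(C)[C@H](O[Si](C)(C)C(C)(C)C)[C@H]1OC(=O)CC(C)C | intermediate (not isolated)
25 | (1S,2R,3S,4S,6S)-2-[(tert-butyldimethylsilyl)oxy]-4-(3-hydroxy-6-methylhepta-1,5-dien-2-yl)-1-methyl-7-oxabicyclo[4.1.0]heptan-3-yl 3-methylbutanoate (both C8 epimers) | CC(C)=CCC(O)C(=C)[C@@H]1C[C@@H]2O[C@]2(C)[C@H](O[Si](C)(C)C(C)(C)C)[C@H]1OC(=O)CC(C)C | intermediate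
26 | (1R,2R,3S,4S,6S)-2-hydroxy-4-(3-hydroxy-6-methylhepta-1,5-dien-2-yl)-1-methyl-7-oxabicyclo[4.1.0]heptan-3-yl 3-methylbutanoate (both C8 epimers) | CC(C)=CCC(O)C(=C)[C@@H]1C[C@@H]2O[C@]2(C)[C@H](O)[C@H]1OC(=O)CC(C)C | intermediate
27 | (1S,3S,4S,6S)-1-methyl-4-(6-methyl-3-oxohepta-1,5-dien-2-yl)-2-oxo-7-oxabicyclo[4.1.0]heptan-3-yl 3-methylbutanoate | CC(C)=CCC(=O)C(=C)[C@@H]1C[C@@H]2O[C@]2(C)C(=O)[C@H]1OC(=O)CC(C)C | intermediate
28 | (1S,3S,4S,6S)-4-[(4E)-6-hydroperoxy-6-methyl-3-oxohepta-1,4-dien-2-yl]-1-methyl-2-oxo-7-oxabicyclo[4.1.0]heptan-3-yl 3-methylbutanoate (CNP0241468.1) | C=C(C(=O)/C=C/C(C)(C)OO)[C@@H]1C[C@@H]2O[C@]2(C)C(=O)[C@H]1OC(=O)CC(C)C | target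

**Count and risks**

Total: 16 steps. Longest linear sequence: 15 steps (steps 1–11 and 13–16, from methyl 3-oxopentanoate); step 12 is a one-step side branch.

Steps most likely to fail:

Step 11. The methyl-ketone enolate may transfer the acyl group of the neighbouring C2 ester onto carbon before it is trapped, or deprotonation may stray to C1 and expel isovalerate by β-elimination. The fallback avoids enolates, sets out from methyl ketone 19 and comes back at allylic alcohol 25. Condensation of 19 with hydrazine hydrate (Et3N, EtOH, rt) should give the hydrazone F1. Iodine and 1,1,3,3-tetramethylguanidine (THF, 0 °C) should then oxidise it with loss of nitrogen to the 2-iodoalkene F2 (Barton vinyl iodide synthesis). F2 takes the place of 21 in the Ni/Cr coupling with 23 under the conditions of step 13, through the same alkenylchromium 24, to give 25.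

Step 16. Hydrogen abstraction from the two methyl groups on C11 competes with abstraction at C9, which would put the peroxide on C10, and the product may fragment under prolonged irradiation. The fallback sets out from 27 and ends at 28 itself, with a different mechanism. Ground-state oxygen with a catalytic amine in the dark (O2, Et3N cat., EtOAc, 0 °C) oxygenates the extended dienol of the C8 ketone at its γ-carbon C11, the base-mediated autoxidation of a β,γ-unsaturated ketone to the γ-hydroperoxy enone. Only the acidic C9 hydrogens are engaged, so the methyl groups cannot react; no new compound arises (entry F0).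

Step 2. The cascade may stall after the conjugate addition, because the dicarbonyl enol can trap the aldehyde as a cyclic hemiacetal, and forcing the ring closure could erode the enantiomeric purity by retro-addition. The fallback keeps the same two ring bonds but changes the order, setting out from Michael adduct 5 (isolated after the amine-catalysed addition) and coming back at 9. Pd(PPh3)4 and morpholine (THF, rt) remove the allyl group first, and the acyclic keto acid F3 loses CO2 to give (3R)-3-(dimethoxymethyl)-5-oxoheptanal F4. This simple 1,5-keto aldehyde is then closed in a separate Robinson-type aldol condensation (pyrrolidine, AcOH, toluene, 50 °C) through the aldol F5 to 9; again only the ethyl-ketone methylene can form a six-membered ring.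

**Further compounds**

F1 | step 11 | (1S,2R,3S,4S,6S)-2-[(tert-butyldimethylsilyl)oxy]-4-(1-hydrazinylideneethyl)-1-methyl-7-oxabicyclo[4.1.0]heptan-3-yl 3-methylbutanoate | CC(=NN)[C@@H]1C[C@@H]2O[C@]2(C)[C@H](O[Si](C)(C)C(C)(C)C)[C@H]1OC(=O)CC(C)C
F2 | step 11 | (1S,2R,3S,4R,6S)-2-[(tert-butyldimethylsilyl)oxy]-4-(1-iodoethenyl)-1-methyl-7-oxabicyclo[4.1.0]heptan-3-yl 3-methylbutanoate | C=C(I)[C@@H]1C[C@@H]2O[C@]2(C)[C@H](O[Si](C)(C)C(C)(C)C)[C@H]1OC(=O)CC(C)C
F0 | step 16 | none | none
F3 | step 2 | 2-[(2R)-1,1-dimethoxy-4-oxobutan-2-yl]-3-oxopentanoic acid | CCC(=O)C(C(=O)O)[C@@H](CC=O)C(OC)OC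
F4 | step 2 | (3R)-3-(dimethoxymethyl)-5-oxoheptanal | CCC(=O)C[C@@H](CC=O)C(OC)OC
F5 | step 2 | (5R)-5-(dimethoxymethyl)-3-hydroxy-2-methylcyclohexan-1-one (diastereomer mixture at C2, C3) | COC(OC)[C@@H]1CC(O)C(C)C(=O)C1
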